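**Strategy.** Ring A is disconnected at C4–C5 (labdane numbering). Returning the gem-dimethyl carbon C4 to C10 leaves a 1,2,2-trimethylcyclopentane (C10, C1, C2, C3, C4), available from (−)-camphoric acid, with C5 as an exocyclic carbinol carbon on a farnesyl-type chain. On ionisation at C5, C4 shifts from C10 to C5: the cyclopentane grows into the cyclohexane of ring A, and the C10 cation so uncovered closes ring B on the C8=C9 alkene. The step exploits the triad C4–C5–C10 of ring A, two quaternary carbons flanking the ring-fusion methine, and sets C5, C9 and C10 in one operation; C17 is oxidised afterwards.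

Key step: step 8

Remark: atom numbers are labdane numbers and are kept for all intermediates (C5 is the carbinol carbon of 10, C10 the quaternary carbon that was C1 of camphoric acid); (1S,3R)-(−)-camphoric acid, the enantiomer of the acid from natural camphor, is assumed to be purchasable.

Step 1
Reactants: 1 (1S,3R)-(−)-camphoric acid
Product: 3 (1S,3R)-3-[(1,3-dioxoisoindolin-2-yl)oxycarbonyl]-1,2,2-trimethylcyclopentane-1-carboxylic acid, via camphoric anhydride 2 (not isolated)
Conditions: N,N'-diisopropylcarbodiimide, CH2Cl2, 0 °C to rt; then N-hydroxyphthalimide, Et3N, 4-(dimethylamino)pyridine (cat.), rt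
Reagents that add atoms: N-hydroxyphthalimide, ON1C(=O)c2ccccc2C1=O
Why: The cis-1,3-diacid should close to the anhydride with the carbodiimide, and N-hydroxyphthalimide should open it at the less hindered carbonyl on the secondary carbon (regioselective anhydride acylation), so that the redox-active ester sits on the carboxyl to be removed and the acid on the quaternary carbon stays free; no stereocentre is touched.

Step 2
Reactants: 3 (1S,3R)-3-[(1,3-dioxoisoindolin-2-yl)oxycarbonyl]-1,2,2-trimethylcyclopentane-1-carboxylic acid
Product: 4 (1S)-1,2,2-trimethylcyclopentane-1-carboxylic acid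
Conditions: Hantzsch ester, Ru(bpy)3Cl2·6H2O (cat.), DMF, blue LEDs, rt
Reagents that add atoms: none
Why: Photoreductive decarboxylation of the N-acyloxyphthalimide (single-electron reduction, loss of CO2 and phthalimide, hydrogen-atom transfer from the Hantzsch ester to the secondary radical) should remove the superfluous carboxyl carbon, while the quaternary stereocentre is not involved.

Step 3
Reactants: 4 (1S)-1,2,2-trimethylcyclopentane-1-carboxylic acid
Product: 5 1-[(1S)-1,2,2-trimethylcyclopentyl]ethan-1-one
Conditions: MeLi (excess), Et2O, 0 °C to reflux; aq. NH4Cl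
Reagents that add atoms: methyllithium, [Li]C
Why: Addition of methyllithium to the lithium carboxylate gives a gem-dialkoxide that collapses to the methyl ketone only on work-up (carboxylic acid to ketone with an organolithium), a reaction that is well suited to hindered acids.

Step 4
Reactants: 6 geranyl acetate
Product: 7 (2E,6E)-8-hydroxy-3,7-dimethylocta-2,6-dien-1-yl acetate
Conditions: SeO2 (cat.), t-BuOOH, salicylic acid (cat.), CH2Cl2, rt
Reagents that add atoms: selenium dioxide, O=[Se]=O (oxygen carrier); tert-butyl hydroperoxide, CC(C)(C)OO (terminal oxidant)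
Why: Riley-type allylic oxidation (ene reaction, then [2,3]-sigmatropic shift) should attack the electron-rich distal alkene at its E-methyl group and spare the alkene that carries the allylic acetate, with the 6E geometry as the known outcome.

Step 5
Reactants: 7 (2E,6E)-8-hydroxy-3,7-dimethylocta-2,6-dien-1-yl acetate
Product: 8 (2E,6E)-8-bromo-3,7-dimethylocta-2,6-dien-1-yl acetate
Conditions: CBr4, PPh3, CH2Cl2, 0 °C
Reagents that add atoms: tetrabromomethane, BrC(Br)(Br)Br
Why: The Appel reaction should convert the primary allylic alcohol into the bromide under neutral conditions, without allylic transposition or loss of the E geometry.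

Step 6
Reactants: 5 1-[(1S)-1,2,2-trimethylcyclopentyl]ethan-1-one; 8 (2E,6E)-8-bromo-3,7-dimethylocta-2,6-dien-1-yl acetate
Product: 9 (2E,6E)-3,7-dimethyl-10-oxo-10-[(1S)-1,2,2-trimethylcyclopentyl]deca-2,6-dien-1-yl acetate
Conditions: LiN(iPr)2, THF, −78 °C; then 8, DMPU, −78 to −30 °C
Reagents that add atoms: none
Why: The methyl ketone can enolise on one side only, so a single lithium enolate forms, and its C-alkylation by the reactive primary allylic bromide at low temperature (enolate alkylation) should outrun attack on the remote acetate; this joins C6 to C7.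

Step 7
Reactants: 9 (2E,6E)-3,7-dimethyl-10-oxo-10-[(1S)-1,2,2-trimethylcyclopentyl]deca-2,6-dien-1-yl acetate
Product: 10 (2E,6E,10S)-10-hydroxy-3,7-dimethyl-10-[(1S)-1,2,2-trimethylcyclopentyl]deca-2,6-dien-1-yl acetate
Conditions: (R)-2-methyl-CBS-oxazaborolidine (C18H20BNO, cat.), catecholborane, toluene, −40 to 0 °C; then MeOH, aq. NaHCO3
Reagents that add atoms: none
Why: In the Corey–Bakshi–Shibata reduction the oxazaborolidine tells the tert-alkyl side of the ketone from the primary alkyl side, so the R catalyst should set the S carbinol (C5) by reagent control, and catecholborane at low temperature should neither hydroborate the trisubstituted alkenes nor reduce the acetate.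

Step 8
Reactants: 10 (2E,6E,10S)-10-hydroxy-3,7-dimethyl-10-[(1S)-1,2,2-trimethylcyclopentyl]deca-2,6-dien-1-yl acetate
Product: 12 (5S,9S,10S)-labda-7,13E-dien-15-yl acetate, via secondary triflate 11 (not isolated)
Conditions: Tf2O, 2,6-di-tert-butyl-4-methylpyridine, CH2Cl2, −78 to −20 °C
Reagents that add atoms: none
Why: Proposed new method: triflation of the hindered carbinol gives 11, whose C5–O bond ionises with antiperiplanar participation of the C10–C4 bond, so that the gem-dimethyl carbon C4 shifts from C10 to C5 (Wagner–Meerwein shift), the tertiary C10 cation is trapped by the C8=C9 alkene and the C8 cation loses H-7 to the pyridine base. The closest known reaction types are the solvolytic ring expansion of (1-alkylcyclopentyl)carbinyl sulfonates (Demjanov-type) and the cation–olefin cyclisation of monocyclofarnesyl-type cations; only their coupling in one cascade is untested. Ring A arises by the 1,2-alkyl shift, which inserts C5 between C10 and C4 and turns the cyclopentane C10–C1–C2–C3–C4 into a cyclohexane, and ring B closes by 6-endo-trig attack of C9 on C10 through a chair transition state. C5 is fixed by inversion at the carbinol carbon made in step 7, C10 by entry of C9 anti to the departing C4 on the camphor-derived quaternary centre, which makes the ring fusion trans, and C9 by the E geometry of the C8=C9 alkene, which places C11 equatorial. The step needs C4 to migrate in preference to C1 or the methyl group, which the higher migratory aptitude of the fully substituted carbon and the relief of strain between the two adjacent quaternary carbons should secure. It also needs the cascade to stop at the bicycle with the alkene at C7–C8, which the acetate-deactivated C13=C14 alkene and the kinetic preference for loss of the axial H-7 in C8 cations of this type should favour, although this regiochemistry is the least secured feature.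

Step 9
Reactants: 12 (5S,9S,10S)-labda-7,13E-dien-15-yl acetate
Product: 13 (5S,9R,10S)-17-hydroxylabda-7,13E-dien-15-yl acetate
Conditions: SeO2 (cat.), t-BuOOH, CH2Cl2, 0 °C to rt
Reagents that add atoms: selenium dioxide, O=[Se]=O (oxygen carrier); tert-butyl hydroperoxide, CC(C)(C)OO (terminal oxidant)
Why: Riley-type allylic oxidation should go to the more substituted end of the ring alkene and there prefer the methyl group C17 over the hindered methine C9, as is usual for drim-7-enes, while the side-chain alkene is deactivated by its allylic acetate; no stereocentre changes (only the descriptor of C9).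

Step 10
Reactants: 13 (5S,9R,10S)-17-hydroxylabda-7,13E-dien-15-yl acetate
Product: 14 (5S,9R,10S)-labda-7,13E-diene-15,17-diyl diacetate (CNP0257931.1)
Conditions: Ac2O, pyridine, 4-(dimethylamino)pyridine (cat.), CH2Cl2, rt
Reagents that add atoms: acetic anhydride, CC(=O)OC(C)=O
Why: Nucleophile-catalysed acetylation of the primary allylic alcohol should give the diacetate without touching alkenes or stereocentres.

**Compound list**
1 | (1S,3R)-(−)-camphoric acid [(1S,3R)-1,2,2-trimethylcyclopentane-1,3-dicarboxylic acid] | OC(=O)[C@@]1(C)CC[C@@H](C(=O)O)C1(C)C | starting material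
2 | (1S,5R)-1,8,8-trimethyl-3-oxabicyclo[3.2.1]octane-2,4-dione (camphoric anhydride) | O=C1OC(=O)[C@@]2(C)CC[C@@H]1C2(C)C | intermediate
3 | (1S,3R)-3-[(1,3-dioxoisoindolin-2-yl)oxycarbonyl]-1,2,2-trimethylcyclopentane-1-carboxylic acid | OC(=O)[C@@]1(C)CC[C@@H](C(=O)ON2C(=O)c3ccccc3C2=O)C1(C)C | intermediate
4 | (1S)-1,2,2-trimethylcyclopentane-1-carboxylic acid | OC(=O)[C@@]1(C)CCCC1(C)C | intermediate
5 | 1-[(1S)-1,2,2-trimethylcyclopentyl]ethan-1-one | CC(=O)[C@@]1(C)CCCC1(C)C | intermediate
6 | geranyl acetate [(2E)-3,7-dimethylocta-2,6-dien-1-yl acetate] | CC(=O)OC/C=C(\C)CCC=C(C)C | starting material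
7 | (2E,6E)-8-hydroxy-3,7-dimethylocta-2,6-dien-1-yl acetate | CC(=O)OC/C=C(\C)CC/C=C(\C)CO | intermediate
8 | (2E,6E)-8-bromo-3,7-dimethylocta-2,6-dien-1-yl acetate | CC(=O)OC/C=C(\C)CC/C=C(\C)CBr | intermediate
9 | (2E,6E)-3,7-dimethyl-10-oxo-10-[(1S)-1,2,2-trimethylcyclopentyl]deca-2,6-dien-1-yl acetate | CC(=O)OC/C=C(\C)CC/C=C(\C)CCC(=O)[C@@]1(C)CCCC1(C)C | intermediate
10 | (2E,6E,10S)-10-hydroxy-3,7-dimethyl-10-[(1S)-1,2,2-trimethylcyclopentyl]deca-2,6-dien-1-yl acetate | CC(=O)OC/C=C(\C)CC/C=C(\C)CC[C@H](O)[C@@]1(C)CCCC1(C)C | intermediate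
11 | (2E,6E,10S)-3,7-dimethyl-10-[(1S)-1,2,2-trimethylcyclopentyl]-10-(trifluoromethanesulfonyloxy)deca-2,6-dien-1-yl acetate | CC(=O)OC/C=C(\C)CC/C=C(\C)CC[C@H](OS(=O)(=O)C(F)(F)F)[C@@]1(C)CCCC1(C)C | intermediate
12 | (5S,9S,10S)-labda-7,13E-dien-15-yl acetate | CC(=O)OC/C=C(\C)CC[C@H]1C(C)=CC[C@H]2C(C)(C)CCC[C@]12C | intermediate
13 | (5S,9R,10S)-17-hydroxylabda-7,13E-dien-15-yl acetate | CC(=O)OC/C=C(\C)CC[C@H]1C(CO)=CC[C@H]2C(C)(C)CCC[C@]12C | intermediate
14 | (5S,9R,10S)-labda-7,13E-diene-15,17-diyl diacetate | CC(=O)OC/C=C(\C)CC[C@H]1C(COC(C)=O)=CC[C@H]2C(C)(C)CCC[C@]12C | target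

**Step count.** Total: 10 steps. Longest linear sequence: 8 steps (1, 2, 3, 6, 7, 8, 9, 10); bromide 8 is made in 2 steps (4, 5).

**Steps most likely to fail**

Step 8. The ionisation may leave the planned channel in several ways: elimination towards C6 before the shift, migration of C1 in place of C4, proton loss from the C10 cation before ring B closes, or proton loss from the C8 cation towards C17 or C9. The fallback uses known chemistry, sets out from 10 and returns at 12. Alcohol 10 is converted with MsCl and Et3N into its methanesulfonate F1. Buffered hydrolysis of F1 (CaCO3, aqueous acetone, reflux) is a classical solvolytic Wagner–Meerwein ring expansion and should give, by capture of the C10 cation with water, the ring-expanded tertiary cyclohexanol F2, in which ring A and C5 are already in place. F2 is then ionised separately with SnCl4 in CH2Cl2 at −78 °C, a tertiary-alcohol-initiated cation–olefin cyclisation of the monocyclofarnesyl type, which closes ring B and gives 12.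

Step 9. Oxidation may occur at the wrong allylic position (C6 or C9), or C17 may be over-oxidised to the enal. The fallback sets out from 12 and returns at 14, so that 13 is bypassed. mCPBA should epoxidise the ring alkene of 12 from the α face to the 7α,8α-epoxide F3. Et2Al(tmp) (diethylaluminium 2,2,6,6-tetramethylpiperidide) opens the epoxide by removal of a C17 proton to the 7α-hydroxy-8(17)-ene F4. PBr3 converts F4 with allylic transposition into the primary 17-bromide F5, and CsOAc in DMF displaces bromide to give 14.

Step 6. The lithium enolate may attack the acetate, proton transfer from the product may lead to double alkylation, or 8 may lose HBr. The fallback sets out from 4 and returns at 9. Acid 4 is converted with (COCl)2 into the acid chloride F6, which acylates the lithium enolate of 2-(trimethylsilyl)ethyl acetate to the β-keto ester F7. Its potassium enolate (K2CO3, acetone) is alkylated by 8 to the alkylated β-keto ester F8 under conditions that do not endanger the acetate. TBAF then removes the silylethyl group, and the β-keto acid loses CO2 to give 9.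

Further compounds
F1 | step 8 | (2E,6E,10S)-10-(methanesulfonyloxy)-3,7-dimethyl-10-[(1S)-1,2,2-trimethylcyclopentyl]deca-2,6-dien-1-yl acetate | CC(=O)OC/C=C(\C)CC/C=C(\C)CC[C@H](OS(C)(=O)=O)[C@@]1(C)CCCC1(C)C
F2 | step 8 | (2E,6E)-9-[(1S,2S)-2-hydroxy-2,6,6-trimethylcyclohexyl]-3,7-dimethylnona-2,6-dien-1-yl acetate | CC(=O)OC/C=C(\C)CC/C=C(\C)CC[C@H]1C(C)(C)CCC[C@]1(C)O
F3 | step 9 | 7α,8α-epoxylabd-13E-en-15-yl acetate (normal labdane series) | CC(=O)OC/C=C(\C)CC[C@H]1[C@]2(C)O[C@@H]2C[C@H]3C(C)(C)CCC[C@]13C
F4 | step 9 | 7α-hydroxylabda-8(17),13E-dien-15-yl acetate | CC(=O)OC/C=C(\C)CC[C@H]1C(=C)[C@H](O)C[C@H]2C(C)(C)CCC[C@]12C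
F5 | step 9 | (5S,9R,10S)-17-bromolabda-7,13E-dien-15-yl acetate | CC(=O)OC/C=C(\C)CC[C@H]1C(CBr)=CC[C@H]2C(C)(C)CCC[C@]12C
F6 | step 6 | (1S)-1,2,2-trimethylcyclopentane-1-carbonyl chloride | ClC(=O)[C@@]1(C)CCCC1(C)C
F7 | step 6 | 2-(trimethylsilyl)ethyl 3-oxo-3-[(1S)-1,2,2-trimethylcyclopentyl]propanoate | C[Si](C)(C)CCOC(=O)CC(=O)[C@@]1(C)CCCC1(C)C
F8 | step 6 | 2-(trimethylsilyl)ethyl (4E,8E)-10-acetoxy-4,8-dimethyl-2-[(1S)-1,2,2-trimethylcyclopentane-1-carbonyl]deca-4,8-dienoate (both epimers at C2) | CC(=O)OC/C=C(\C)CC/C=C(\C)CC(C(=O)OCC[Si](C)(C)C)C(=O)[C@@]1(C)CCCC1(C)C
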